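**Retrosynthetic overview**

1. Target 11 ⇒ diol 8: the two ester C–O bonds are made last, one at a time. The butanoate C–O bond is formed first and site-selectively at the less hindered C6 CH2OH (key step); the acetate on the hindered C4 CH2OH closes the route.
2. Diol 8 ⇒ diester 7 (ester reduction) ⇒ 5-methyl diester 5 (the CH2CH2Cl arm comes from the lateral CH3 and ICH2Cl).
3. Diester 5 ⇒ enaminone 2 + dimethyl 3-methylglutaconate 3 by a [3+3] benzannulation that puts CO2Me, CH3, CO2Me on C4, C5, C6 and H on C7.
4. Ring order: the gem-dimethyl five-membered ring is bought with ketone 1; the benzene ring is the only ring formed (step 2). Indane numbering throughout: C2 = CMe2, C3a/C7a = fusion carbons, C7 = ArH.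

Assumption: the target has no stereocentre (it is achiral), so no stereocontrol is needed; 3,3-dimethylcyclopentanone is bought as a catalogue ketone.

**Route**

Step 1
Reactants: 1 3,3-dimethylcyclopentan-1-one
Product: 2 (E)-2-[(dimethylamino)methylidene]-4,4-dimethylcyclopentan-1-one
Conditions: Me2NCH(OMe)2 (1.5 equiv), toluene, 110 °C, MeOH distilled off
Reagents that add atoms: N,N-dimethylformamide dimethyl acetal, COC(OC)N(C)C
Why: Enaminone formation (aminomethylenation of a ketone α-CH2); only the α-CH2 remote from the quaternary carbon is unhindered, which fixes the later CH2–CMe2–CH2 bridge between the two fusion carbons.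

Step 2
Reactants: 2 (E)-2-[(dimethylamino)methylidene]-4,4-dimethylcyclopentan-1-one; 3 dimethyl 3-methylpent-2-enedioate (dimethyl 3-methylglutaconate, commercial E/Z mixture)
Product: 5 dimethyl 2,2,5-trimethyl-2,3-dihydro-1H-indene-4,6-dicarboxylate, via dienyl diester adduct 4 (not isolated)
Conditions: DBU (1.2 equiv), 4 Å molecular sieves, MeCN, 60 °C
Reagents that add atoms: none
Why: Base-mediated [3+3] benzannulation (glutaconate version of the Prelog hydroxyisophthalate synthesis): the symmetric glutaconate anion adds to the enaminone β-carbon with loss of Me2NH, the second ester α-carbon closes onto the ring ketone (intramolecular aldol) and loss of water gives the arene.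

Step 3
Reactants: 5 dimethyl 2,2,5-trimethyl-2,3-dihydro-1H-indene-4,6-dicarboxylate
Product: 7 dimethyl 5-(2-chloroethyl)-2,2-dimethyl-2,3-dihydro-1H-indene-4,6-dicarboxylate, via benzylic lithium species 6 (not isolated)
Conditions: LiN(iPr)2 (1.1 equiv), THF, −78 °C; then cannulated into ICH2Cl (3 equiv), THF, −78 → −40 °C
Reagents that add atoms: chloroiodomethane, ClCI
Why: Lateral lithiation of an ortho-toluate (the C5 methyl is flanked by two esters and is the most acidic benzylic site) followed by SN2 alkylation at the C–I bond; inverse addition into excess electrophile suppresses E1cB loss of HCl from the product.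

Step 4
Reactants: 7 dimethyl 5-(2-chloroethyl)-2,2-dimethyl-2,3-dihydro-1H-indene-4,6-dicarboxylate
Product: 8 [5-(2-chloroethyl)-2,2-dimethyl-2,3-dihydro-1H-indene-4,6-diyl]dimethanol
Conditions: iBu2AlH (5 equiv), CH2Cl2, −78 → 0 °C; aq. KNaC4H4O6 work-up
Reagents that add atoms: none
Why: Hydride reduction of both aryl esters to benzylic alcohols; the primary chloride is inert to iBu2AlH at this temperature and the neutral tartrate work-up avoids alkoxide closure onto the chloroethyl arm.

Step 5
Reactants: 8 [5-(2-chloroethyl)-2,2-dimethyl-2,3-dihydro-1H-indene-4,6-diyl]dimethanol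
Product: 10 [5-(2-chloroethyl)-4-(hydroxymethyl)-2,2-dimethyl-2,3-dihydro-1H-inden-6-yl]methyl butanoate (C6 ester, C4 CH2OH free), via 2-butanoyl triazolium ion 9 (not isolated)
Conditions: butanal (1.0 equiv, slow addition), 2-(2,6-diisopropylphenyl)-6,7-dihydro-5H-pyrrolo[2,1-c][1,2,4]triazol-2-ium tetrafluoroborate (10 mol%), DBU (10 mol%), 3,3',5,5'-tetra-tert-butyldiphenoquinone (1.05 equiv), THF, 0 °C; stopped near 90% conversion, mono-ester purified by chromatography
Reagents that add atoms: butanal, CCCC=O
Why: Proposed new method: oxidative carbene-catalysed esterification used to tell apart two primary benzylic alcohols. Butanal is turned (Breslow intermediate, quinone oxidation) into acyl azolium 9, whose carbonyl is shielded by the N-(2,6-diisopropylphenyl) group; no uncatalysed acyl donor is present, so every acyl transfer must pass through this crowded species. The C6 CH2OH (one ortho H, C7) should reach it, while the C4 CH2OH (flanked by the ring CH2 and the chloroethyl arm) should react much more slowly. The closest known reaction type is oxidative NHC acylation of alcohols via acyl azolium ions, which is selective for primary over secondary OH and for OH over NH but has not been used to separate two primary benzylic OH groups by ortho substitution.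

Step 6
Reactants: 10 [5-(2-chloroethyl)-4-(hydroxymethyl)-2,2-dimethyl-2,3-dihydro-1H-inden-6-yl]methyl butanoate
Product: 11 [4-(acetoxymethyl)-5-(2-chloroethyl)-2,2-dimethyl-2,3-dihydro-1H-inden-6-yl]methyl butanoate (target)
Conditions: Ac2O (1.5 equiv), pyridine, DMAP (5 mol%), CH2Cl2, 0 °C → rt
Reagents that add atoms: acetic anhydride, CC(=O)OC(C)=O
Why: DMAP-catalysed acetylation (nucleophilic acyl transfer) of the remaining hindered primary alcohol; the butanoate and the primary chloride are untouched under these weakly basic conditions.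

**Compound list**

1 | 3,3-dimethylcyclopentan-1-one | CC1(C)CCC(=O)C1 | starting material
2 | (E)-2-[(dimethylamino)methylidene]-4,4-dimethylcyclopentan-1-one | CN(C)/C=C1\CC(C)(C)CC1=O | intermediate
3 | dimethyl 3-methylpent-2-enedioate (E isomer drawn; E/Z mixture used) | COC(=O)/C=C(\C)CC(=O)OC | starting material
4 | dimethyl 2-[(4,4-dimethyl-2-oxocyclopentylidene)methyl]-3-methylpent-2-enedioate (formed in the flask, alkene geometry not defined) | COC(=O)CC(C)=C(C=C1CC(C)(C)CC1=O)C(=O)OC | intermediate
5 | dimethyl 2,2,5-trimethyl-2,3-dihydro-1H-indene-4,6-dicarboxylate | COC(=O)c1cc2CC(C)(C)Cc2c(C(=O)OC)c1C | intermediate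
6 | [4,6-bis(methoxycarbonyl)-2,2-dimethyl-2,3-dihydro-1H-inden-5-yl]methyllithium (formed in the flask) | [Li]Cc1c(C(=O)OC)cc2CC(C)(C)Cc2c1C(=O)OC | intermediate
7 | dimethyl 5-(2-chloroethyl)-2,2-dimethyl-2,3-dihydro-1H-indene-4,6-dicarboxylate | COC(=O)c1cc2CC(C)(C)Cc2c(C(=O)OC)c1CCCl | intermediate
8 | [5-(2-chloroethyl)-2,2-dimethyl-2,3-dihydro-1H-indene-4,6-diyl]dimethanol | OCc1cc2CC(C)(C)Cc2c(CO)c1CCCl | intermediate
9 | 3-butanoyl-2-(2,6-diisopropylphenyl)-6,7-dihydro-5H-pyrrolo[2,1-c][1,2,4]triazol-2-ium tetrafluoroborate (formed in the flask) | CCCC(=O)c1n2CCCc2n[n+]1-c1c(C(C)C)cccc1C(C)C.F[B-](F)(F)F | intermediate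
10 | [5-(2-chloroethyl)-4-(hydroxymethyl)-2,2-dimethyl-2,3-dihydro-1H-inden-6-yl]methyl butanoate | CCCC(=O)OCc1cc2CC(C)(C)Cc2c(CO)c1CCCl | intermediate
11 | [4-(acetoxymethyl)-5-(2-chloroethyl)-2,2-dimethyl-2,3-dihydro-1H-inden-6-yl]methyl butanoate | CCCC(=O)OCc1cc2c(c(COC(C)=O)c1CCCl)CC(C)(C)C2 | target

**Step count and risks**

Total steps: 6. Longest linear sequence: 6 (from ketone 1).

The three steps most likely to fail:

Step 5 (the proposed new step). The steric gap between the two CH2OH groups may be too small, giving the regioisomeric mono-ester and some bis-ester, and the basic medium could let an alkoxide close onto the chloroethyl arm to give an isochroman. The fallback uses known chemistry and replaces catalyst control by a protecting-group detour. It sets out from diol 8: TrCl (1.05 equiv), Et3N, DMAP, CH2Cl2, 0 °C puts the very bulky trityl group on the less hindered C6 alcohol to give [5-(2-chloroethyl)-2,2-dimethyl-6-(trityloxymethyl)-2,3-dihydro-1H-inden-4-yl]methanol F5. Ac2O/pyridine then gives [5-(2-chloroethyl)-2,2-dimethyl-6-(trityloxymethyl)-2,3-dihydro-1H-inden-4-yl]methyl acetate F6. HCO2H in Et2O removes the trityl group to give [5-(2-chloroethyl)-6-(hydroxymethyl)-2,2-dimethyl-2,3-dihydro-1H-inden-4-yl]methyl acetate F7, and butanoyl chloride/pyridine in CH2Cl2 brings the sequence back to the route at target 11.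

Step 2. The glutaconate is less acidic than a 3-oxoglutarate; ring closure may stall at adduct 4, or the C3 methyl of 4 may act as the nucleophile and give a homophthalate isomer. The fallback sets out from enaminone 2 and uses the classical Prelog condensation with dimethyl 3-oxopentanedioate (NaOMe, MeOH, reflux) to give dimethyl 5-hydroxy-2,2-dimethyl-2,3-dihydro-1H-indene-4,6-dicarboxylate F1. Tf2O/pyridine in CH2Cl2 at 0 °C converts it into dimethyl 2,2-dimethyl-5-{[(trifluoromethyl)sulfonyl]oxy}-2,3-dihydro-1H-indene-4,6-dicarboxylate F2, and Suzuki methylation (trimethylboroxine, Pd(OAc)2, SPhos, K3PO4, toluene/H2O, 100 °C) returns to the route at diester 5.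

Step 3. Anion 6 may self-condense, deprotonation may compete at the ring CH2 next to the C4 ester, or product 7 may lose HCl to the vinyl arene. The fallback sets out from diester 5 and traps the same anion with formaldehyde instead (LiN(iPr)2, THF, −78 °C; paraformaldehyde; warm to rt). The alkoxide closes onto the less hindered C6 ester to give the δ-lactone methyl 7,7-dimethyl-1-oxo-3,4,6,7,8-pentahydro-1H-cyclopenta[g]isochromene-5-carboxylate-type lactone ester F3 (C5 CH2CH2O joined to the C6 carbonyl, C4 CO2Me kept). SOCl2 with ZnCl2 (cat.) at 80 °C opens the lactone to methyl 6-(chlorocarbonyl)-5-(2-chloroethyl)-2,2-dimethyl-2,3-dihydro-1H-indene-4-carboxylate F4, and MeOH/pyridine at 0 °C returns to the route at diester 7.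

**Further compounds**

F1 | step 2 | dimethyl 5-hydroxy-2,2-dimethyl-2,3-dihydro-1H-indene-4,6-dicarboxylate | COC(=O)c1cc2CC(C)(C)Cc2c(C(=O)OC)c1O
F2 | step 2 | dimethyl 2,2-dimethyl-5-{[(trifluoromethyl)sulfonyl]oxy}-2,3-dihydro-1H-indene-4,6-dicarboxylate | COC(=O)c1cc2CC(C)(C)Cc2c(C(=O)OC)c1OS(=O)(=O)C(F)(F)F
F3 | step 3 | δ-lactone ester (C5 CH2CH2O closed onto the C6 carbonyl, C4 CO2Me kept) | COC(=O)c1c2CC(C)(C)Cc2cc3C(=O)OCCc13
F4 | step 3 | methyl 6-(chlorocarbonyl)-5-(2-chloroethyl)-2,2-dimethyl-2,3-dihydro-1H-indene-4-carboxylate | COC(=O)c1c2CC(C)(C)Cc2cc(C(Cl)=O)c1CCCl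
F5 | step 5 | [5-(2-chloroethyl)-2,2-dimethyl-6-(trityloxymethyl)-2,3-dihydro-1H-inden-4-yl]methanol | OCc1c2CC(C)(C)Cc2cc(COC(c3ccccc3)(c3ccccc3)c3ccccc3)c1CCCl
F6 | step 5 | [5-(2-chloroethyl)-2,2-dimethyl-6-(trityloxymethyl)-2,3-dihydro-1H-inden-4-yl]methyl acetate | CC(=O)OCc1c2CC(C)(C)Cc2cc(COC(c3ccccc3)(c3ccccc3)c3ccccc3)c1CCCl
F7 | step 5 | [5-(2-chloroethyl)-6-(hydroxymethyl)-2,2-dimethyl-2,3-dihydro-1H-inden-4-yl]methyl acetate | CC(=O)OCc1c2CC(C)(C)Cc2cc(CO)c1CCCl
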